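The ratio I wanted was intermediate A per substrate once a flask has stopped moving: substrate ⇌ intermediate A is a proposed step, and the readings show substrate but not intermediate A.

| flask | substrate | reagent | remark | time |
|---|---|---|---|---|
| maple | 0.0013 M | 1.6 mM (in portions, 2) | run made earlier; portions every 8.0 s |  |
| cedar | 0.0030 M | 1.6 mM (in portions, 2) | run made earlier; portions every 8.0 s |  |
| flask | 0.0020 M | 1.60 mM (in portions, 2) | the portions of reagent follow each other after 8.0 s, the first at the start | 10 min |

- maple (time / min: substrate / %, target / %, side product / %): 1.50: 7.1, 34.1, 51.0; 3.00: 6.3, 36.3, 52.3; 5.00: 5.8, 36.1, 52.6; 6.00: 6.5, 36.5, 52.3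
- cedar (time / min: substrate / %, target / %, side product / %): 0.500: 28.7, 14.2, 24.0; 1.00: 27.2, 19.1, 28.4; 2.50: 27.6, 19.6, 28.2; 6.00: 26.8, 19.0, 28.2

(scatter of a reading: 0.3 percentage points)

- the analysis behind the earlier runs scatters by 0.3 percentage points, standard deviation
- steps that have been proposed: substrate <-> intermediate A; reagent + intermediate A -> intermediate B; reagent + intermediate A -> intermediate C; intermediate B -> target; intermediate C -> side product; intermediate C <-> intermediate D; 2 reagent -> self-condensation product
- the reaction counts as stopped when no species that holds the substrate changes by six tenths of a point or more over the second half of the time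

- which holds at 10 min: what has brought the reaction to rest, or that it has not come to rest (all of the substrate has reacted / it is still moving / the reagent has run out first / forward and back rates have come level)
- share of the substrate used up at 10 min
- target at 10 min, in percent of the substrate charged
- side product at 10 min, in percent of the substrate charged
- intermediate A at 10 min, in percent of the substrate charged
- amount of target if the flask were left three thousand times as long, in percent of the substrate charged

In both runs the readings after the first stand level within their scatter while substrate remains, so I took the reagent as the limiting reagent and averaged those readings.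

Maple shows 6.20 % substrate and 88.7 % target plus side product, which leaves 5.10 % unseen. Cedar shows 27.2 % and 47.5 %, which leaves 25.3 % unseen.

I took the unseen part as intermediate A. Its ratio to substrate is 0.823 in maple, where a small difference carries the scatter, and 0.930 in cedar. I carried the cedar reading forward as ρ, the resting ratio, intermediate A per substrate at rest.

Next I read the products. One reagent gave 0.721 of product in maple and 0.891 in cedar. The flask's substrate lies near the geometric middle of the two runs, 1.97 mM, so I took the mean, 0.806. That gives the flask 64.5 % of product and leaves 35.5 % as substrate plus intermediate A.

With ρ this splits into 18.4 % substrate and 17.1 % intermediate A, a conversion of 81.6 %. Maple's target share of product, 0.409, gives 26.4 % target and 38.1 % side product.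

The forecast said the reagent has run out first, with conversion 81.8 %, target 26.9 %, side product 39 %, intermediate A 15.8 % and a long-time target of 26.9 %, on the ground that “With no reagent left, target stays put”.

The outcome in the flask was that the reagent has run out first, with 0 % of it remaining at 10.0 min, and it gave conversion 82.5 %, target 27.0 %, side product 39.4 %, intermediate A 16.1 % and a long-time target of 27.0 %. In the flask the substrate left, 17.5 %, multiplied by ρ gives 16.3 % intermediate A, against the 16.1 % found.

    substrate ⇌ intermediate A (K = 0.920, k = 0.0960 s⁻¹)
    reagent + intermediate A → intermediate B (k = 130 L mol⁻¹ s⁻¹)
    reagent + intermediate A → intermediate C (k = 190 L mol⁻¹ s⁻¹)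
    intermediate B → target (k = 0.0680 s⁻¹)
    intermediate C → side product (k = 0.120 s⁻¹)
    intermediate C ⇌ intermediate D (K = 0.180, k = 1.00 s⁻¹)
    2 reagent → self-condensation product (k = 20.0 L mol⁻¹ s⁻¹)

For the neighbouring flask with 6.4 × 10⁻⁴ M of reagent, I counted one product per reagent, which leaves 68.0 % as substrate plus intermediate A. With ρ at 0.930 that gives a conversion of 64.8 % and 32.8 % intermediate A. The computed neighbouring flask gave 63.7 % and 33.4 %.

The numbers in the tables stem from a simulated flask for an exercise; the scatter is artificial.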